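**Plan**

1. Numbering: C1 (bridgehead carbinol), C2 (CH2), C3 (amide carbon), C4 (carbinol), C5 (bridgehead CH), C6 (methoxy carbon), C7 and C8 (epoxide carbons, C8 on C1), C9 (ketone). Ring A is C1–C5 with C9, ring B is C5–C8 with C1 and C9, and exo means the face of a ring turned away from the other ring.
2. Retrosynthesis: remove the C4 silyl and C1 4-methoxybenzyl groups and the O-methyl group, take the C7–C8 epoxide back to the C6 allylic alcohol, transpose that to the C6=C7–C8=O enone and saturate it, then cut C1–C2 and C4–C5.
3. Enabling feature: C1 carries oxygen and lies between the C9 ketone and the oxidised C8, so ring B is a 2-alkoxycyclohexane-1,3-dione whose two acidic sites, C1 and C5, can be spanned by the three-carbon amido-enal C2–C3–C4, which already bears the dodecenoyl amide.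
4. Forward: ring B is bought as cyclohexane-1,3-dione; ring A is closed in one flask by conjugate addition (C1–C2) and bridged aldol (C4–C5); ring B is then dehydrogenated, epoxidised, transposed, epoxidised again, methylated and unmasked.
5. Stereochemistry: C1 and C5 come from a chiral primary amine choosing one of two enantiotopic ketones; C3 and C4 from the chair transition state of the aldol; C6 from exo attack of peroxide on the enone; C7 and C8 from epoxidation directed by the exo C6 hydroxyl.

Key step: step 6

Assumption: the quinine-derived primary amine is taken to select the ketone that leads to the (1S,5R) ketol 11; if the sense proves opposite, the quinidine-derived pseudoenantiomer is used with nothing else changed.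
Remark: locants and descriptors in the names follow the numbering of the plan; absolute configuration is fixed by the SMILES in the compound list.

**Step 1**
Reactants: 1 cyclohexane-1,3-dione
Product: 2 2-diazocyclohexane-1,3-dione
Conditions: 4-acetamidobenzenesulfonyl azide, Et3N, MeCN, 0 °C → rt
Reagents that add atoms: 4-acetamidobenzenesulfonyl azide, CC(=O)Nc1ccc(cc1)S(=O)(=O)N=[N+]=[N-]
Why: Regitz diazo transfer, in which the enolate of the 1,3-dione attacks the sulfonyl azide and the triazene collapses to the diazo dione and the sulfonamide, is the standard preparation of this compound.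

**Step 2**
Reactants: 2 2-diazocyclohexane-1,3-dione; 3 4-methoxybenzyl alcohol
Product: 4 2-(4-methoxybenzyloxy)cyclohexane-1,3-dione (present largely as its enol)
Conditions: Rh2(OAc)4 (1 mol%), 3 (2 equiv), slow addition of 2, 1,2-dichloroethane, 80 °C
Reagents that add atoms: none
Why: Rh2(OAc)4 turns the diazo dione into an electrophilic carbenoid that the alcohol oxygen captures (O–H insertion through an oxonium ylide and proton shift) faster than Wolff rearrangement or attack on the anisyl ring can occur.

**Step 3**
Reactants: 5 (E)-dodec-2-enoic acid; 6 aminoacetaldehyde dimethyl acetal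
Product: 7 (E)-N-(2,2-dimethoxyethyl)dodec-2-enamide
Conditions: DCC, HOBt (cat.), CH2Cl2, 0 °C → rt
Reagents that add atoms: none
Why: Carbodiimide amide coupling, in which the hydroxybenzotriazole ester acylates the primary amine much faster than the amine adds in conjugate fashion to the enoate.

**Step 4**
Reactants: 7 (E)-N-(2,2-dimethoxyethyl)dodec-2-enamide
Product: 8 (E)-N-(2-oxoethyl)dodec-2-enamide
Conditions: 1 M aq. HCl, THF, rt; used without storage
Reagents that add atoms: water, O
Why: Acid-catalysed acetal hydrolysis, to which the unsaturated secondary amide is inert, should release the N-acylamino aldehyde.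

**Step 5**
Reactants: 8 (E)-N-(2-oxoethyl)dodec-2-enamide
Product: 9 (E)-N-(1-formylvinyl)dodec-2-enamide (the 2-amidoacrolein)
Conditions: 37% aq. CH2O, pyrrolidine (10 mol%), EtCO2H (10 mol%), i-PrOH, 45 °C; kept cold and used at once
Reagents that add atoms: formaldehyde, C=O
Why: Amine-catalysed Mannich α-methylenation, in which the pyrrolidine enamine of 8 adds to the formaldehyde-derived iminium ion and the Mannich base eliminates pyrrolidine to give the α-substituted acrolein.

**Step 6**
Reactants: 4 2-(4-methoxybenzyloxy)cyclohexane-1,3-dione; 9 (E)-N-(1-formylvinyl)dodec-2-enamide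
Product: 11 (1S,3S,4R,5R)-3-[(E)-dodec-2-enamido]-4-hydroxy-1-(4-methoxybenzyloxy)bicyclo[3.3.1]nonane-8,9-dione, via keto aldehyde 10 (not isolated)
Conditions: Et3N (10 mol%), toluene, 0 °C → rt; then 9-amino-9-deoxy-epi-quinine (20 mol%), CF3CO2H (50 mol%), rt, same flask
Reagents that add atoms: none
Why: Proposed new method: the triethylammonium enolate of 4 adds through carbon to the β-carbon of enal 9 (C1–C2), giving 10, in which C1 is a prochiral quaternary carbon flanked by two enantiotopic ketones and the α-amido aldehyde carbon C3 epimerises freely through its enol or enamine. The primary amine salt then condenses with one ketone, and the C5 terminus of the resulting enamine attacks the aldehyde in a 6-(enolendo)-exo-trig aldol that closes ring A and turns that ketone into C9; the ketol cannot dehydrate because the alkene would sit at a bridgehead. The closest known reaction type is the amine-catalysed Michael addition and bridged aldol of 2-alkylcyclohexane-1,3-diones with enals, together with primary-amine-catalysed desymmetrising aldolisations of 2,2-disubstituted 1,3-diones; a 2-amidoacrolein acceptor, an alkoxy-substituted dione and an aldehyde that epimerises during ring closure have not been shown. C1 and C5 are set by the catalyst, which chooses between the enantiotopic ketones; C3 is set by the chair-like transition state, which takes the amide equatorial (exo) from the rapidly equilibrating aldehyde epimers (dynamic kinetic resolution); C4 is set by hydrogen bonding of the aldehyde oxygen to the enamine N–H and ammonium site, which places the hydroxyl axial and syn to C9. The step needs enantiotopic-group selectivity and carbon over oxygen alkylation: because the dione is symmetric the conjugate addition fixes no stereocentre and may run without the chiral amine, O-adducts revert, and adding the primary amine only after the conjugate addition keeps the free dione from tying up the catalyst as a vinylogous amide.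

**Step 7**
Reactants: 11 the ketol from step 6
Product: 12 3-exo-[(E)-dodec-2-enamido]-4-(tert-butyldimethylsilyloxy)-1-(4-methoxybenzyloxy)bicyclo[3.3.1]nonane-8,9-dione
Conditions: t-BuMe2SiOTf, 2,6-lutidine, CH2Cl2, –78 → 0 °C
Reagents that add atoms: tert-butyldimethylsilyl triflate, CC(C)(C)[Si](C)(C)OS(=O)(=O)C(F)(F)F
Why: Silyl triflate silylation of a hindered secondary alcohol, which blocks retro-aldol opening of ring A in the basic steps ahead and leaves the amide unchanged after work-up.

**Step 8**
Reactants: 12 the C4 silyl ether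
Product: 14 3-exo-[(E)-dodec-2-enamido]-4-(tert-butyldimethylsilyloxy)-1-(4-methoxybenzyloxy)bicyclo[3.3.1]non-6-ene-8,9-dione, via trimethylsilyl enol ether 13 (not isolated)
Conditions: Me3SiOTf, Et3N, CH2Cl2, 0 °C; evaporation, filtration in pentane; Pd(OAc)2 (1.1 equiv), MeCN, rt
Reagents that add atoms: none
Why: Saegusa–Ito dehydrogenation: only C7 can be enolised (C1 is quaternary and C9 lies between a quaternary carbon and a bridgehead CH), so the silyl enol ether forms at C7=C8 and β-hydride elimination from the palladium enolate gives the C6=C7 enone, while the amide silylated in passing is restored on work-up.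

**Step 9**
Reactants: 14 the C6=C7 enone
Product: 15 6,7-exo-epoxy-3-exo-[(E)-dodec-2-enamido]-4-(tert-butyldimethylsilyloxy)-1-(4-methoxybenzyloxy)bicyclo[3.3.1]nonane-8,9-dione
Conditions: t-BuOOH (decane), DBU, CH2Cl2, 0 °C → rt
Reagents that add atoms: tert-butyl hydroperoxide, CC(C)(C)OO
Why: Weitz–Scheffer nucleophilic epoxidation, in which tert-butylperoxide adds to C6 from the exo face (the endo face is covered by ring A) and the enolate closes the oxirane, setting C6 with oxygen exo.

**Step 10**
Reactants: 15 the 6,7-epoxy ketone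
Product: 17 3-exo-[(E)-dodec-2-enamido]-6-exo-hydroxy-4-(tert-butyldimethylsilyloxy)-1-(4-methoxybenzyloxy)bicyclo[3.3.1]non-7-en-9-one, via epoxy hydrazone 16 (not isolated)
Conditions: N2H4·H2O (3 equiv), AcOH, degassed MeOH, 0 °C → rt; acetone quench
Reagents that add atoms: none
Why: Wharton transposition, in which the C8 hydrazone opens the epoxide to an alkenyl diazene that loses N2, moving the alkene to C7=C8 and leaving the C6–O bond and its exo configuration untouched; the more electrophilic epoxy ketone should condense before the shielded C9 ketone.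

**Step 11**
Reactants: 17 the C6 allylic alcohol
Product: 18 7,8-exo-epoxy-3-exo-[(E)-dodec-2-enamido]-6-exo-hydroxy-4-(tert-butyldimethylsilyloxy)-1-(4-methoxybenzyloxy)bicyclo[3.3.1]nonan-9-one
Conditions: VO(acac)2 (10 mol%), t-BuOOH (decane), CH2Cl2, 0 °C → rt
Reagents that add atoms: tert-butyl hydroperoxide, CC(C)(C)OO
Why: Vanadium-catalysed hydroxyl-directed epoxidation of a cyclic allylic alcohol, in which the vanadate ester of the exo, pseudo-axial C6 hydroxyl delivers oxygen to its own face, also the open convex face, so C7 and C8 are set exo and the electron-poor enamide alkene is left alone.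

**Step 12**
Reactants: 18 the epoxy alcohol
Product: 19 7,8-exo-epoxy-3-exo-[(E)-dodec-2-enamido]-6-exo-methoxy-4-(tert-butyldimethylsilyloxy)-1-(4-methoxybenzyloxy)bicyclo[3.3.1]nonan-9-one
Conditions: MeI (excess), Ag2O, 4 Å molecular sieves, MeCN, 40 °C, dark
Reagents that add atoms: iodomethane, CI
Why: Purdie methylation under non-basic conditions, which avoids alkoxide-driven retro-aldol cleavage of C5–C6 and should spare the amide N–H and the epoxide, which is cis to the hydroxyl and so cannot undergo Payne rearrangement.

**Step 13**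
Reactants: 19 the C6 methyl ether
Product: 20 7,8-exo-epoxy-3-exo-[(E)-dodec-2-enamido]-1-hydroxy-6-exo-methoxy-4-(tert-butyldimethylsilyloxy)bicyclo[3.3.1]nonan-9-one
Conditions: DDQ, CH2Cl2–pH 7 phosphate buffer, 0 °C → rt
Reagents that add atoms: none
Why: Oxidative cleavage of the 4-methoxybenzyl ether by DDQ (benzylic hydride abstraction, then hydrolysis of the oxocarbenium ion) under buffered conditions that epoxide, silyl ether and enamide tolerate.

**Step 14**
Reactants: 20 the C1 alcohol
Product: 21 (1S,3S,4R,5S,6S,7S,8S)-3-[(E)-dodec-2-enamido]-7,8-epoxy-1,4-dihydroxy-6-methoxybicyclo[3.3.1]nonan-9-one (CNP0137540.1)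
Conditions: HF·pyridine, pyridine, THF, 0 °C → rt
Reagents that add atoms: none
Why: Fluoride-mediated desilylation with pyridine-buffered HF·pyridine, mild enough for the epoxide and the two β-hydroxy ketone units, frees the C4 hydroxyl.

**Compound list**

1 | cyclohexane-1,3-dione | O=C1CCCC(=O)C1 | starting material
2 | 2-diazocyclohexane-1,3-dione | O=C1CCCC(=O)C1=[N+]=[N-] | intermediate
3 | 4-methoxybenzyl alcohol | COc1ccc(CO)cc1 | starting material
4 | 2-(4-methoxybenzyloxy)cyclohexane-1,3-dione | O=C1CCCC(=O)C1OCc1ccc(OC)cc1 | intermediate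
5 | (E)-dodec-2-enoic acid | CCCCCCCCC/C=C/C(=O)O | starting material
6 | aminoacetaldehyde dimethyl acetal | NCC(OC)OC | starting material
7 | (E)-N-(2,2-dimethoxyethyl)dodec-2-enamide | CCCCCCCCC/C=C/C(=O)NCC(OC)OC | intermediate
8 | (E)-N-(2-oxoethyl)dodec-2-enamide | CCCCCCCCC/C=C/C(=O)NCC=O | intermediate
9 | (E)-N-(1-formylvinyl)dodec-2-enamide | CCCCCCCCC/C=C/C(=O)NC(=C)C=O | intermediate
10 | 2-[2-((E)-dodec-2-enamido)-3-oxopropyl]-2-(4-methoxybenzyloxy)cyclohexane-1,3-dione (C3 epimers interconvert; formed in the flask) | CCCCCCCCC/C=C/C(=O)NC(C=O)CC1(OCc2ccc(OC)cc2)C(=O)CCCC1=O | intermediate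
11 | (1S,3S,4R,5R)-3-[(E)-dodec-2-enamido]-4-hydroxy-1-(4-methoxybenzyloxy)bicyclo[3.3.1]nonane-8,9-dione (amide exo and equatorial; hydroxyl axial, syn to C9) | CCCCCCCCC/C=C/C(=O)N[C@H]1C[C@@]2(OCc3ccc(OC)cc3)C(=O)[C@@H]([C@H]1O)CCC2=O | intermediate
12 | C4 tert-butyldimethylsilyl ether of 11 | CCCCCCCCC/C=C/C(=O)N[C@H]1C[C@@]2(OCc3ccc(OC)cc3)C(=O)[C@@H]([C@H]1O[Si](C)(C)C(C)(C)C)CCC2=O | intermediate
13 | C7=C8 trimethylsilyl enol ether of 12 (formed in the flask) | CCCCCCCCC/C=C/C(=O)N[C@H]1C[C@@]2(OCc3ccc(OC)cc3)C(=O)[C@@H]([C@H]1O[Si](C)(C)C(C)(C)C)CC=C2O[Si](C)(C)C | intermediate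
14 | C6=C7 enone (bicyclo[3.3.1]non-6-ene-8,9-dione) | CCCCCCCCC/C=C/C(=O)N[C@H]1C[C@@]2(OCc3ccc(OC)cc3)C(=O)[C@@H]([C@H]1O[Si](C)(C)C(C)(C)C)C=CC2=O | intermediate
15 | 6,7-exo-epoxy-8,9-dione | CCCCCCCCC/C=C/C(=O)N[C@H]1C[C@@]2(OCc3ccc(OC)cc3)C(=O)[C@@H]([C@H]1O[Si](C)(C)C(C)(C)C)[C@@H]4O[C@@H]4C2=O | intermediate
16 | C8 hydrazone of 15 (formed in the flask) | CCCCCCCCC/C=C/C(=O)N[C@H]1C[C@@]2(OCc3ccc(OC)cc3)C(=O)[C@@H]([C@H]1O[Si](C)(C)C(C)(C)C)[C@@H]4O[C@@H]4C2=NN | intermediate
17 | 6-exo-hydroxy-non-7-en-9-one (C7=C8 alkene) | CCCCCCCCC/C=C/C(=O)N[C@H]1C[C@@]2(OCc3ccc(OC)cc3)C(=O)[C@@H]([C@H]1O[Si](C)(C)C(C)(C)C)[C@H](O)C=C2 | intermediate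
18 | 7,8-exo-epoxy-6-exo-hydroxy-nonan-9-one | CCCCCCCCC/C=C/C(=O)N[C@H]1C[C@@]2(OCc3ccc(OC)cc3)C(=O)[C@@H]([C@H]1O[Si](C)(C)C(C)(C)C)[C@H](O)[C@@H]4O[C@@H]42 | intermediate
19 | 7,8-exo-epoxy-6-exo-methoxy-nonan-9-one, C1 4-methoxybenzyl ether, C4 silyl ether | CCCCCCCCC/C=C/C(=O)N[C@H]1C[C@@]2(OCc3ccc(OC)cc3)C(=O)[C@@H]([C@H]1O[Si](C)(C)C(C)(C)C)[C@H](OC)[C@@H]4O[C@@H]42 | intermediate
20 | 7,8-exo-epoxy-1-hydroxy-6-exo-methoxy-nonan-9-one, C4 silyl ether | CCCCCCCCC/C=C/C(=O)N[C@H]1C[C@@]2(O)C(=O)[C@@H]([C@H]1O[Si](C)(C)C(C)(C)C)[C@H](OC)[C@@H]4O[C@@H]42 | intermediate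
21 | (1S,3S,4R,5S,6S,7S,8S)-3-[(E)-dodec-2-enamido]-7,8-epoxy-1,4-dihydroxy-6-methoxybicyclo[3.3.1]nonan-9-one | CCCCCCCCC/C=C/C(=O)N[C@H]1C[C@@]2(O)C(=O)[C@@H]([C@H]1O)[C@H](OC)[C@@H]1O[C@@H]12 | target

**Step count and risks**

Total step count: 14. Longest linear sequence: 12 steps (steps 3–5, then 6–14, from (E)-dodec-2-enoic acid); the dione branch (steps 1 and 2) joins at step 6.

Steps most likely to fail:

Step 6 (carries the label). The chiral amine may engage the aldehyde instead of the hindered ketone, so that ring closure is slow or does not discriminate between the enantiotopic carbonyls. The C4 hydroxyl may also close equatorial, and the amidoacrolein may oligomerise before it is consumed. The fallback uses known chemistry and sets out from 4 and 9. Conjugate addition with Et3N (10 mol%) in CH2Cl2 would give keto aldehyde 10, which is isolated. Pyrrolidine and AcOH in CHCl3 would then close the bridged aldol under equilibrating, achiral conditions to the racemic ketol, that is 11 together with its mirror image ent-11 F1. Preparative chromatography on a cellulose carbamate chiral stationary phase separates the two, and the route is rejoined at 11.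

Step 10. Hydrazine may also condense with the C9 ketone, and the β-hydroxy ketone formed may undergo retro-aldol opening of ring B in the basic medium. The fallback sets out from 12 and avoids both the enone and hydrazine. KN(SiMe3)2 (2.2 equiv) and N-phenyl-bis(trifluoromethanesulfonimide) in THF at –78 °C would give the C7=C8 enol triflate F2. Reduction with Pd(OAc)2, PPh3, Bu3N and HCO2H in DMF at 60 °C would give the C7=C8 alkene F3. Riley allylic hydroxylation with catalytic SeO2 and t-BuOOH in CH2Cl2 should then put the hydroxyl on C6, the only allylic C–H position of the ring alkene, from the exo face through the ene reaction and [2,3] shift. This comes back to the route at 17 and replaces steps 8 to 10.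

Step 12. Methylation of a hindered hydroxyl, deactivated by the neighbouring epoxide, may be slow enough for N-methylation of the amide or retro-aldol cleavage to compete. The fallback sets out from 17 and changes the order of events and the directing group. The allylic alcohol is methylated first (Ag2O and MeI, or Me3OBF4 with 1,8-bis(dimethylamino)naphthalene since no epoxide is yet present) to give the 6-exo-methoxy alkene F4. DDQ in buffered CH2Cl2 then frees the bridgehead hydroxyl to give the 1-hydroxy-6-exo-methoxy alkene F5. Epoxidation with mCPBA and NaHCO3 in CH2Cl2 at 0 °C should occur on the exo face, guided by hydrogen bonding to the C1 hydroxyl (which leans to that face) and by ring A shielding the endo face. This returns to the route at 20.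

**Further compounds**

F1 | step 6 | ent-11, (1R,3R,4S,5S)-3-[(E)-dodec-2-enamido]-4-hydroxy-1-(4-methoxybenzyloxy)bicyclo[3.3.1]nonane-8,9-dione | CCCCCCCCC/C=C/C(=O)N[C@@H]1C[C@]2(OCc3ccc(OC)cc3)C(=O)[C@H]([C@@H]1O)CCC2=O
F2 | step 10 | C7=C8 enol triflate of 12 (8-trifluoromethanesulfonyloxy-non-7-en-9-one) | CCCCCCCCC/C=C/C(=O)N[C@H]1C[C@@]2(OCc3ccc(OC)cc3)C(=O)[C@@H]([C@H]1O[Si](C)(C)C(C)(C)C)CC=C2OS(=O)(=O)C(F)(F)F
F3 | step 10 | 3-exo-[(E)-dodec-2-enamido]-4-(tert-butyldimethylsilyloxy)-1-(4-methoxybenzyloxy)bicyclo[3.3.1]non-7-en-9-one | CCCCCCCCC/C=C/C(=O)N[C@H]1C[C@@]2(OCc3ccc(OC)cc3)C(=O)[C@@H]([C@H]1O[Si](C)(C)C(C)(C)C)CC=C2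
F4 | step 12 | 6-exo-methoxy-non-7-en-9-one, C1 4-methoxybenzyl ether, C4 silyl ether | CCCCCCCCC/C=C/C(=O)N[C@H]1C[C@@]2(OCc3ccc(OC)cc3)C(=O)[C@@H]([C@H]1O[Si](C)(C)C(C)(C)C)[C@H](OC)C=C2
F5 | step 12 | 1-hydroxy-6-exo-methoxy-non-7-en-9-one, C4 silyl ether | CCCCCCCCC/C=C/C(=O)N[C@H]1C[C@@]2(O)C(=O)[C@@H]([C@H]1O[Si](C)(C)C(C)(C)C)[C@H](OC)C=C2
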